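**Retrosynthetic overview**

1. Locants (squalene-type): C2–C11 = oxepane/cyclohexane half (C2 = CMe2–O, C3 = CHOH, C6 = angular C–Me, C7 = ring CH–O, C10 = C(Me)OH, C11 = ring CH); C12–C13 = CH2CH2 bridge; C14–C23 = hydroazulenone (C14=C15(Me)–C16=O, C19 = C(Me)OH, C23 = CMe2).
2. Key disconnection C11–C12. C11 is α to the carbinol carbon C10, and C12–C13–C14 is an allyl unit ending at the β-carbon of the C14=C15–C16=O enone. A C10 ketone with a C11 ester (8) and the tertiary vinyl carbinol of the vinylogous ester (26) are therefore joined by a Carroll reaction through the array C11–C(=O)–O–C14–C13=C12, with loss of CO2. The C13=C14–C15=C16(OMe) diene that remains is the masked enone.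
3. After the union: MeMgBr on the C10 ketone (axial OH), then aqueous acid frees the enone and removes both silyl ethers.
4. West rings: oxepane, then cyclohexane, in one epoxonium cascade of an acyclic bis-epoxide β-ketoester made from geraniol (two epoxidations of opposite sense).
5. East rings: cyclopentene first (ring-closing metathesis of linalool); two Claisen rearrangements place the two cis side chains; the seven-membered ring is closed last by an intramolecular Claisen condensation.

Key step: step 19

Remark: (S)-(+)-linalool and the L-fructose-derived enantiomer of the Shi ketone are taken as purchasable in high enantiomeric purity.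

**Route**

Step 1
Reactants: 1 geraniol
Product: 2 (2R,3R)-2,3-epoxygeraniol
Conditions: Ti(OiPr)4 (5 mol %), D-(−)-diethyl tartrate (6 mol %), t-BuOOH, 4 Å molecular sieves, CH2Cl2, −20 °C
Reagents that add atoms: tert-butyl hydroperoxide CC(C)(C)OO
Why: Sharpless asymmetric epoxidation of the allylic alcohol, in which the D-tartrate complex delivers oxygen to the face that gives the (2R,3R)-oxirane while the remote alkene, which is not bound to titanium, stays untouched.

Step 2
Reactants: 2 (2R,3R)-2,3-epoxygeraniol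
Product: 3 (2R,3R,6S)-2,3:6,7-diepoxy-3,7-dimethyloctan-1-ol
Conditions: L-fructose-derived Shi ketone (0.3 equiv), KHSO5 (as its triple salt), K2CO3, Bu4NHSO4, MeCN/dimethoxymethane/aqueous buffer pH 10.5, 0 °C
Reagents that add atoms: potassium peroxymonosulfate [K+].[O-]S(=O)(=O)OO
Why: Shi epoxidation (chiral dioxirane, spiro transition state) of the remaining trisubstituted alkene under reagent control, the L-series ketone setting the new oxirane CH as S, opposite in sense to the first oxirane as the target requires.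

Step 3
Reactants: 3 (2R,3R,6S)-2,3:6,7-diepoxy-3,7-dimethyloctan-1-ol
Product: 4 primary iodide of 3 (configuration unchanged)
Conditions: I2, PPh3, imidazole, CH2Cl2, 0 °C
Reagents that add atoms: iodine II
Why: Garegg–Samuelsson iodination (SN2 on the alkoxyphosphonium ion) of the primary alcohol in a buffered medium that leaves both oxiranes closed and touches no stereocenter.

Step 4
Reactants: 4 primary iodide; 5 tert-butyl acetoacetate
Product: 6 tert-butyl diepoxy β-ketoester
Conditions: LDA (2.1 equiv), THF, 0 °C; then 4, −78 → 0 °C; H2O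
Reagents that add atoms: none
Why: alkylation of the acetoacetate dianion at its terminal carbon, the more nucleophilic site, by the primary iodide (SN2), with no stereocenter formed.

Step 5
Reactants: 6 tert-butyl diepoxy β-ketoester
Product: 7 (Z)-triethylsilyl enol ether of 6
Conditions: NaH, THF, 0 °C; Et3SiCl
Reagents that add atoms: chlorotriethylsilane CC[Si](Cl)(CC)CC
Why: O-silylation of the sodium enolate of the β-ketoester, which fixes the future nucleophilic carbon between ketone and ester without any Lewis acid that could open the oxiranes.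

Step 6
Reactants: 7 (Z)-triethylsilyl enol ether
Product: 8 tert-butyl (3S,5aR,9aR)-2,2,5a-trimethyl-7-oxo-3-(triethylsilyloxy)decahydro-1-benzoxepine-6-carboxylate (C6 epimers and enol)
Conditions: Et3SiOTf (0.2 equiv), 2,6-di-tert-butyl-4-methylpyridine (0.3 equiv), CH2Cl2, −78 °C
Reagents that add atoms: none
Why: silyl-triflate-triggered tandem oxa-/carbacyclisation of a bis-epoxide ended by a silyl enol ether, in which the silylated terminal oxirane is opened at its tertiary carbon by the oxygen of the internal oxirane (oxepane, 7-endo) and the epoxonium ion is opened at its tertiary carbon by the enol ether carbon through a chair transition state (cyclohexane, 6-endo, anti), so that the oxirane configurations are carried into the trans-fused bicycle (retention at both CH–O carbons, inversion at the quaternary carbon) and the silyl group is relayed to the C3 oxygen.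

Step 7
Reactants: 9 (S)-(+)-linalool
Product: 10 (1S)-1-methylcyclopent-2-en-1-ol
Conditions: second-generation Grubbs catalyst (1 mol %), CH2Cl2, 40 °C
Reagents that add atoms: none
Why: ring-closing olefin metathesis of the 1,6-diene, driven by loss of gaseous isobutene, with the carbinol stereocenter not involved.

Step 8
Reactants: 10 (1S)-1-methylcyclopent-2-en-1-ol; 11 isobutyryl chloride
Product: 12 (1S)-1-methylcyclopent-2-en-1-yl 2-methylpropanoate
Conditions: n-BuLi, THF, −78 °C; then 11, −78 → 0 °C
Reagents that add atoms: none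
Why: acylation of the lithium alkoxide by the acid chloride (nucleophilic acyl substitution) under base, so that the ionisable tertiary allylic ester never meets acid and the carbinol configuration is retained.

Step 9
Reactants: 12 (1S)-1-methylcyclopent-2-en-1-yl 2-methylpropanoate
Product: 15 2-methyl-2-[(1R)-3-methylcyclopent-2-en-1-yl]propanoic acid, via silyl ketene acetal 13 (not isolated), via trimethylsilyl ester 14 (not isolated)
Conditions: LDA, THF, −78 °C; Me3SiCl; −78 → 50 °C; then 1 M HCl, THF
Reagents that add atoms: none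
Why: Ireland–Claisen rearrangement, whose [3,3] shift is suprafacial on the cyclopentenyl unit, so that the C–O stereocenter is traded for the new C–C stereocenter on the same ring face (R) while the quaternary carbon is formed intramolecularly from a tetrasubstituted ketene acetal that has no geometry issue.

Step 10
Reactants: 15 2-methyl-2-[(1R)-3-methylcyclopent-2-en-1-yl]propanoic acid
Product: 16 2-methyl-2-[(1R)-3-methylcyclopent-2-en-1-yl]pentan-3-one
Conditions: EtLi (2.5 equiv), Et2O, 0 °C → rt; then H2O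
Reagents that add atoms: ethyllithium [Li]CC
Why: ketone synthesis from a carboxylic acid, in which the lithium carboxylate takes up one ethyllithium to a geminal dialkoxide that collapses to the ethyl ketone only on work-up, the stereocenter staying untouched.

Step 11
Reactants: 16 2-methyl-2-[(1R)-3-methylcyclopent-2-en-1-yl]pentan-3-one
Product: 17 (4R)-2-methyl-4-(2-methyl-3-oxopentan-2-yl)cyclopent-2-en-1-one
Conditions: CrO3, 3,5-dimethylpyrazole, CH2Cl2, −20 °C
Reagents that add atoms: chromium trioxide O=[Cr](=O)=O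
Why: chromium-mediated allylic oxidation at the only allylic ring methylene, the other allylic ring position being a hindered tertiary CH, which gives the 2-methylcyclopentenone without touching the stereocenter.

Step 12
Reactants: 17 (4R)-2-methyl-4-(2-methyl-3-oxopentan-2-yl)cyclopent-2-en-1-one
Product: 18 2-[(1R,4S)-4-hydroxy-3-methylcyclopent-2-en-1-yl]-2-methylpentan-3-one
Conditions: NaBH4, CeCl3·7H2O, MeOH, −78 °C
Reagents that add atoms: none
Why: Luche 1,2-reduction, in which hydride adds to the enone carbonyl from the face opposite the bulky C4 side chain to give the cis allylic alcohol (4S), the α-quaternary saturated ketone being too hindered to react at this temperature.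

Step 13
Reactants: 18 2-[(1R,4S)-4-hydroxy-3-methylcyclopent-2-en-1-yl]-2-methylpentan-3-one; 19 triethyl orthoacetate
Product: 21 ethyl 2-[(1R,5R)-2-methyl-5-(2-methyl-3-oxopentan-2-yl)cyclopent-2-en-1-yl]acetate, via mixed ketene acetal 20 (not isolated)
Conditions: EtCO2H (cat.), xylenes, 140 °C, EtOH distilled off
Reagents that add atoms: none
Why: Johnson–Claisen rearrangement, whose suprafacial [3,3] shift delivers the acetate carbon to the ring face that carried the hydroxyl, i.e. cis to the existing side chain (new stereocenter R), and moves the double bond to the methyl-bearing position needed for step 14.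

Step 14
Reactants: 21 ethyl 2-[(1R,5R)-2-methyl-5-(2-methyl-3-oxopentan-2-yl)cyclopent-2-en-1-yl]acetate
Product: 22 ethyl 2-[(1R,2R,5R)-2-hydroxy-2-methyl-5-(2-methyl-3-oxopentan-2-yl)cyclopentyl]acetate
Conditions: Co(acac)2 (20 mol %), PhSiH3, O2 (1 atm), THF, rt
Reagents that add atoms: dioxygen O=O
Why: Mukaiyama hydration (hydrogen-atom transfer from a cobalt hydride, O2 trapping, reduction of the peroxide by the silane), Markovnikov-selective for the methyl-bearing carbon, the tertiary radical being trapped on the face opposite the two cis side chains to give the 2R alcohol while ketone and ester are inert.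

Step 15
Reactants: 22 ethyl 2-[(1R,2R,5R)-2-hydroxy-2-methyl-5-(2-methyl-3-oxopentan-2-yl)cyclopentyl]acetate
Product: 23 (1R,3aR,8aR)-1-hydroxy-1,4,4,6-tetramethyloctahydroazulene-5,7(1H,6H)-dione (cis-fused; C6 epimers and enol)
Conditions: KOtBu (2.5 equiv), THF, 0 °C → rt; then 1 M HCl to pH 5
Reagents that add atoms: none
Why: intramolecular Claisen (Dieckmann-type) condensation, in which the ketone can enolise only toward its CH2 because the other α-carbon is quaternary, the enolate closes the seven-membered ring on the ester (7-exo-trig) and deprotonation of the 1,3-diketone drives the equilibrium, the ring-fusion stereocenters not being enolisable.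

Step 16
Reactants: 23 (1R,3aR,8aR)-1-hydroxy-1,4,4,6-tetramethyloctahydroazulene-5,7(1H,6H)-dione
Product: 24 (1R,3aR,8aR)-1-hydroxy-7-methoxy-1,4,4,6-tetramethyl-2,3,3a,4,8,8a-hexahydroazulen-5(1H)-one
Conditions: HC(OMe)3, MeOH, camphorsulfonic acid (cat.), rt
Reagents that add atoms: trimethyl orthoformate COC(OC)OC
Why: acid-catalysed enol ether formation of a cyclic 1,3-diketone (vinylogous ester synthesis), in which methanol attacks the less hindered carbonyl remote from the gem-dimethyl carbon, so that the ketone left is the one flanked by the quaternary carbon.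

Step 17
Reactants: 24 (1R,3aR,8aR)-1-hydroxy-7-methoxy-1,4,4,6-tetramethyl-2,3,3a,4,8,8a-hexahydroazulen-5(1H)-one
Product: 25 triethylsilyl ether of 24
Conditions: Et3SiOTf, 2,6-lutidine, CH2Cl2, −78 °C
Reagents that add atoms: triethylsilyl trifluoromethanesulfonate CC[Si](CC)(CC)OS(=O)(=O)C(F)(F)F
Why: silylation of the hindered tertiary alcohol with a silyl triflate and a pyridine base, so that only one hydroxyl is free in step 19, with no stereocenter touched.

Step 18
Reactants: 25 triethylsilyl ether of 24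
Product: 26 (1R,3aR,8aR)-5-ethenyl-7-methoxy-1,4,4,6-tetramethyl-1-(triethylsilyloxy)-1,2,3,3a,4,5,8,8a-octahydroazulen-5-ol (C5 epimers)
Conditions: CH2=CHMgBr, CeCl3, THF, −78 → 0 °C; aqueous NaHCO3
Reagents that add atoms: vinylmagnesium bromide C=C[Mg]Br
Why: 1,2-addition of the organocerium reagent to the ketone of the vinylogous ester (first half of a Stork–Danheiser sequence, stopped before the acid step), CeCl3 suppressing enolisation, the configuration of the new carbinol carbon being irrelevant because it becomes sp2 in step 19.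

Step 19
Reactants: 8 tert-butyl (3S,5aR,9aR)-2,2,5a-trimethyl-7-oxo-3-(triethylsilyloxy)decahydro-1-benzoxepine-6-carboxylate; 26 (1R,3aR,8aR)-5-ethenyl-7-methoxy-1,4,4,6-tetramethyl-1-(triethylsilyloxy)-1,2,3,3a,4,5,8,8a-octahydroazulen-5-ol
Product: 30 (3S,5aR,6R,9aR)-6-{(2Z)-2-[(1R,3aR,8aR)-7-methoxy-1,4,4,6-tetramethyl-1-(triethylsilyloxy)-2,3,3a,4,8,8a-hexahydroazulen-5(1H)-ylidene]ethyl}-2,2,5a-trimethyl-3-(triethylsilyloxy)octahydro-1-benzoxepin-7(2H)-one, via acylketene 27 (not isolated), via allyl β-ketoester 28 (not isolated), via β-keto acid 29 (not isolated)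
Conditions: 26 (1.1 equiv), 4 Å molecular sieves, xylenes, 135 °C, slow N2 sweep
Reagents that add atoms: none
Why: On heating, the enolised tert-butyl β-ketoester loses tert-butanol to an acylketene that acylates the only free hydroxyl, the tertiary vinyl carbinol of 26; the allyl β-ketoester then undergoes the Carroll rearrangement, a [3,3] shift of its enol through the array C11–C(=O)–O–C14–C13=C12 that forms the C11–C12 bond, and the resulting β-keto acid loses CO2. The closest known reaction is the thermal Carroll reaction of a β-ketoester with a tertiary vinyl carbinol (the linalool to geranylacetone type), used here as a fragment coupling with the carboxyl carbon as a traceless tether. No ring is closed, the six-membered array being only a transition state, and if the very ionisable ester dissociates instead, recombination of the alkoxypentadienyl cation with the keto-carboxylate at its unhindered CH2 terminus should lead to the same product. The one new stereocenter, C11 (position 6 of the benzoxepine), is set after loss of CO2 by ketonisation of the enol under equilibrating conditions, which places the side chain equatorial and H-11 axial, anti to the axial angular methyl (6R), so that the C6 epimers and enol of 8, the C5 epimers of 26 and both geometries of the new exocyclic alkene converge. The step needs acylation at the right oxygen (secured by silylation of the other tertiary alcohol) and bond formation at the vinyl CH2 terminus and not at the methoxy-bearing terminus of the second allyl unit (secured by sterics, since the latter would create a fully substituted carbon), and it leaves the C13=C14–C15=C16(OMe) dienol ether that keeps the future enone carbonyl masked in step 20.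

Step 20
Reactants: 30 coupled ketone
Product: 31 (3S,5aR,6R,7S,9aR)-6-{(2Z)-2-[(1R,3aR,8aR)-7-methoxy-1,4,4,6-tetramethyl-1-(triethylsilyloxy)-2,3,3a,4,8,8a-hexahydroazulen-5(1H)-ylidene]ethyl}-2,2,5a,7-tetramethyl-3-(triethylsilyloxy)decahydro-1-benzoxepin-7-ol
Conditions: MeMgBr, CeCl3, THF, −78 °C; aqueous NH4Cl
Reagents that add atoms: methylmagnesium bromide C[Mg]Br
Why: 1,2-addition of the methylcerium reagent to the cyclohexanone, in which the axial path is blocked by the syn-axial angular methyl so that methyl enters equatorially and the hydroxyl becomes axial (7S), the dienol ether keeping the second carbonyl masked.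

Step 21
Reactants: 31 tertiary alcohol
Product: 32 target, (3S,5aR,6R,7S,9aR)-6-{2-[(1R,3aR,8aR)-1-hydroxy-1,4,4,6-tetramethyl-7-oxo-1,2,3,3a,4,7,8,8a-octahydroazulen-5-yl]ethyl}-2,2,5a,7-tetramethyldecahydro-1-benzoxepine-3,7-diol
Conditions: 0.5 M HCl, THF/H2O (4:1), 0 °C → rt
Reagents that add atoms: water O
Why: aqueous acid hydrolysis of the 1-methoxydiene (protonation at the exocyclic carbon, water on the oxocarbenium ion), which gives the conjugated tetrasubstituted enone as the thermodynamic isomer and cleaves both triethylsilyl ethers in the same operation without touching a stereocenter.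

**Compound list**

1 | geraniol, (2E)-3,7-dimethylocta-2,6-dien-1-ol | CC(C)=CCC/C(C)=C/CO | starting material
2 | [(2R,3R)-3-methyl-3-(4-methylpent-3-en-1-yl)oxiran-2-yl]methanol | OC[C@H]1O[C@]1(C)CCC=C(C)C | intermediate
3 | [(2R,3R)-3-{2-[(2S)-3,3-dimethyloxiran-2-yl]ethyl}-3-methyloxiran-2-yl]methanol | OC[C@H]1O[C@]1(C)CC[C@@H]2OC2(C)C | intermediate
4 | (2S,3R)-3-{2-[(2S)-3,3-dimethyloxiran-2-yl]ethyl}-2-(iodomethyl)-3-methyloxirane | IC[C@H]1O[C@]1(C)CC[C@@H]2OC2(C)C | intermediate
5 | tert-butyl 3-oxobutanoate (tert-butyl acetoacetate) | CC(=O)CC(=O)OC(C)(C)C | starting material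
6 | tert-butyl 5-[(2R,3R)-3-{2-[(2S)-3,3-dimethyloxiran-2-yl]ethyl}-3-methyloxiran-2-yl]-3-oxopentanoate | CC(C)(C)OC(=O)CC(=O)CC[C@H]1O[C@]1(C)CC[C@@H]2OC2(C)C | intermediate
7 | tert-butyl (2Z)-5-[(2R,3R)-3-{2-[(2S)-3,3-dimethyloxiran-2-yl]ethyl}-3-methyloxiran-2-yl]-3-(triethylsilyloxy)pent-2-enoate | CC[Si](CC)(CC)O/C(CC[C@H]1O[C@]1(C)CC[C@@H]2OC2(C)C)=C\C(=O)OC(C)(C)C | intermediate
8 | tert-butyl (3S,5aR,9aR)-2,2,5a-trimethyl-7-oxo-3-(triethylsilyloxy)decahydro-1-benzoxepine-6-carboxylate (C6 epimers and enol) | CC(C)(C)OC(=O)C1[C@@]2(C)CC[C@H](O[Si](CC)(CC)CC)C(C)(C)O[C@@H]2CCC1=O | intermediate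
9 | (S)-(+)-linalool, (3S)-3,7-dimethylocta-1,6-dien-3-ol | CC(C)=CCC[C@](C)(O)C=C | starting material
10 | (1S)-1-methylcyclopent-2-en-1-ol | C1C[C@](C)(O)C=C1 | intermediate
11 | 2-methylpropanoyl chloride (isobutyryl chloride) | CC(C)C(Cl)=O | starting material
12 | (1S)-1-methylcyclopent-2-en-1-yl 2-methylpropanoate | C1C[C@](C)(OC(=O)C(C)C)C=C1 | intermediate
13 | trimethyl[(2-methyl-1-{[(1S)-1-methylcyclopent-2-en-1-yl]oxy}prop-1-en-1-yl)oxy]silane | C1C[C@](C)(OC(O[Si](C)(C)C)=C(C)C)C=C1 | intermediate
14 | trimethylsilyl 2-methyl-2-[(1R)-3-methylcyclopent-2-en-1-yl]propanoate | CC1=C[C@@H](CC1)C(C)(C)C(=O)O[Si](C)(C)C | intermediate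
15 | 2-methyl-2-[(1R)-3-methylcyclopent-2-en-1-yl]propanoic acid | CC1=C[C@@H](CC1)C(C)(C)C(O)=O | intermediate
16 | 2-methyl-2-[(1R)-3-methylcyclopent-2-en-1-yl]pentan-3-one | CC1=C[C@@H](CC1)C(C)(C)C(=O)CC | intermediate
17 | (4R)-2-methyl-4-(2-methyl-3-oxopentan-2-yl)cyclopent-2-en-1-one | CC1=C[C@@H](CC1=O)C(C)(C)C(=O)CC | intermediate
18 | 2-[(1R,4S)-4-hydroxy-3-methylcyclopent-2-en-1-yl]-2-methylpentan-3-one | CC1=C[C@@H](C[C@@H]1O)C(C)(C)C(=O)CC | intermediate
19 | 1,1,1-triethoxyethane (triethyl orthoacetate) | CC(OCC)(OCC)OCC | starting material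
20 | 2-{(1R,4S)-4-[(1-ethoxyethenyl)oxy]-3-methylcyclopent-2-en-1-yl}-2-methylpentan-3-one | CC1=C[C@@H](C[C@@H]1OC(=C)OCC)C(C)(C)C(=O)CC | intermediate
21 | ethyl 2-[(1R,5R)-2-methyl-5-(2-methyl-3-oxopentan-2-yl)cyclopent-2-en-1-yl]acetate | CC1=CC[C@@H](C(C)(C)C(=O)CC)[C@H]1CC(=O)OCC | intermediate
22 | ethyl 2-[(1R,2R,5R)-2-hydroxy-2-methyl-5-(2-methyl-3-oxopentan-2-yl)cyclopentyl]acetate | C[C@@]1(O)CC[C@@H](C(C)(C)C(=O)CC)[C@H]1CC(=O)OCC | intermediate
23 | (1R,3aR,8aR)-1-hydroxy-1,4,4,6-tetramethyloctahydroazulene-5,7(1H,6H)-dione (C6 epimers and enol) | CC1C(=O)C(C)(C)[C@@H]2CC[C@@](C)(O)[C@@H]2CC1=O | intermediate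
24 | (1R,3aR,8aR)-1-hydroxy-7-methoxy-1,4,4,6-tetramethyl-2,3,3a,4,8,8a-hexahydroazulen-5(1H)-one | COC1=C(C)C(=O)C(C)(C)[C@@H]2CC[C@@](C)(O)[C@@H]2C1 | intermediate
25 | (1R,3aR,8aR)-7-methoxy-1,4,4,6-tetramethyl-1-(triethylsilyloxy)-2,3,3a,4,8,8a-hexahydroazulen-5(1H)-one | COC1=C(C)C(=O)C(C)(C)[C@@H]2CC[C@@](C)(O[Si](CC)(CC)CC)[C@@H]2C1 | intermediate
26 | (1R,3aR,8aR)-5-ethenyl-7-methoxy-1,4,4,6-tetramethyl-1-(triethylsilyloxy)-1,2,3,3a,4,5,8,8a-octahydroazulen-5-ol (C5 epimers) | COC1=C(C)C(O)(C=C)C(C)(C)[C@@H]2CC[C@@](C)(O[Si](CC)(CC)CC)[C@@H]2C1 | intermediate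
27 | (3S,5aR,9aR)-2,2,5a-trimethyl-6-(oxomethylidene)-3-(triethylsilyloxy)octahydro-1-benzoxepin-7(2H)-one | O=C=C1[C@@]2(C)CC[C@H](O[Si](CC)(CC)CC)C(C)(C)O[C@@H]2CCC1=O | intermediate
28 | (1R,3aR,8aR)-5-ethenyl-7-methoxy-1,4,4,6-tetramethyl-1-(triethylsilyloxy)-1,2,3,3a,4,5,8,8a-octahydroazulen-5-yl (3S,5aR,9aR)-2,2,5a-trimethyl-7-oxo-3-(triethylsilyloxy)decahydro-1-benzoxepine-6-carboxylate | COC1=C(C)C(OC(=O)C3[C@@]4(C)CC[C@H](O[Si](CC)(CC)CC)C(C)(C)O[C@@H]4CCC3=O)(C=C)C(C)(C)[C@@H]2CC[C@@](C)(O[Si](CC)(CC)CC)[C@@H]2C1 | intermediate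
29 | (3S,5aR,9aR)-6-{(2Z)-2-[(1R,3aR,8aR)-7-methoxy-1,4,4,6-tetramethyl-1-(triethylsilyloxy)-2,3,3a,4,8,8a-hexahydroazulen-5(1H)-ylidene]ethyl}-2,2,5a-trimethyl-7-oxo-3-(triethylsilyloxy)decahydro-1-benzoxepine-6-carboxylic acid | OC(=O)C3(C/C=C1\C(C)=C(OC)C[C@H]2[C@](C)(O[Si](CC)(CC)CC)CC[C@H]2C1(C)C)[C@@]4(C)CC[C@H](O[Si](CC)(CC)CC)C(C)(C)O[C@@H]4CCC3=O | intermediate
30 | (3S,5aR,6R,9aR)-6-{(2Z)-2-[(1R,3aR,8aR)-7-methoxy-1,4,4,6-tetramethyl-1-(triethylsilyloxy)-2,3,3a,4,8,8a-hexahydroazulen-5(1H)-ylidene]ethyl}-2,2,5a-trimethyl-3-(triethylsilyloxy)octahydro-1-benzoxepin-7(2H)-one | CC1=C(OC)C[C@H]2[C@](C)(O[Si](CC)(CC)CC)CC[C@H]2C(C)(C)/C1=C/C[C@@H]3[C@@]4(C)CC[C@H](O[Si](CC)(CC)CC)C(C)(C)O[C@@H]4CCC3=O | intermediate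
31 | (3S,5aR,6R,7S,9aR)-6-{(2Z)-2-[(1R,3aR,8aR)-7-methoxy-1,4,4,6-tetramethyl-1-(triethylsilyloxy)-2,3,3a,4,8,8a-hexahydroazulen-5(1H)-ylidene]ethyl}-2,2,5a,7-tetramethyl-3-(triethylsilyloxy)decahydro-1-benzoxepin-7-ol | CC1=C(OC)C[C@H]2[C@](C)(O[Si](CC)(CC)CC)CC[C@H]2C(C)(C)/C1=C/C[C@@H]3[C@@]4(C)CC[C@H](O[Si](CC)(CC)CC)C(C)(C)O[C@@H]4CC[C@]3(C)O | intermediate
32 | (3S,5aR,6R,7S,9aR)-6-{2-[(1R,3aR,8aR)-1-hydroxy-1,4,4,6-tetramethyl-7-oxo-1,2,3,3a,4,7,8,8a-octahydroazulen-5-yl]ethyl}-2,2,5a,7-tetramethyldecahydro-1-benzoxepine-3,7-diol | CC1=C(CC[C@@H]2[C@@]3(C)CC[C@H](O)C(C)(C)O[C@@H]3CC[C@]2(C)O)C(C)(C)[C@@H]2CC[C@@](C)(O)[C@@H]2CC1=O | target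

**Step count and risks**

Total step count: 21. Longest linear sequence: 15 steps (9 → 32, steps 7–21); the west branch takes 6 steps (1 → 8) before the union.

Steps most likely to fail:

Step 19 (key step). O-Acylation of the hindered tertiary carbinol may be outrun by its ionisation and elimination, or the ketene may be lost to adventitious water, so that the ester tether never forms and no C–C bond results. The fallback sets out from 8 and 26 and comes back at 30. A Tsuji–Trost allylation in which Et3B activates the carbinol of 26 directly (Pd(PPh3)4, Et3B, 4 Å molecular sieves, THF, 40 °C) should alkylate the α-carbon of 8 with the unhindered CH2 terminus of the π-allyl complex and give the α-quaternary tert-butyl ester F1. Conversion of the tert-butyl ester into the silyl ester with Me3SiOTf/2,6-lutidine (CH2Cl2, 0 °C) and mild aqueous work-up then set the β-keto acid free, which loses CO2 to give 30.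

Step 6. The silyl triflate may activate the internal instead of the terminal oxirane, or the weakly nucleophilic, ester-conjugated enol ether may lose the race for the epoxonium ion to triflate or oxygen capture, so that the cascade stops short or is misdirected. The fallback sets out from 6 and comes back at 8.
- Heating 6 in wet dioxane (100 °C) converts the tert-butyl β-ketoester, by way of the acylketene and the β-keto acid, into the methyl ketone F2.
- LDA/Et3SiCl (−78 °C) gives the terminal silyl enol ether F3, the terminating group with the closest precedent for this cascade, which under the conditions of step 6 should give the bicyclic ketone F4.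
- Dehydrogenation with 2-iodoxybenzoic acid (DMSO, 70 °C) can only occur away from the quaternary carbon and gives the enone F5.
- The only sp3 α-carbon left in F5 is the desired one, so LDA followed by di-tert-butyl dicarbonate should give the β-ketoester F6.
- H2 over Pd/C saturates the enone double bond and returns 8.

Step 18. Enolisation of the vinylogous ester may compete with addition at the carbonyl flanked by the quaternary carbon, and acid-triggered allylic transposition may occur during isolation of the carbinol. The fallback sets out from 25 and comes back at 26: the slimmer ethynylmagnesium bromide (CeCl3, THF, −78 → 0 °C) should add to give the propargylic carbinol F7, and semi-hydrogenation (H2, Pd/CaCO3 poisoned with Pb(OAc)2, quinoline, EtOAc) gives 26.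

Further compounds
F1 | step 19 | tert-butyl (3S,5aR,9aR)-6-{(2Z)-2-[(1R,3aR,8aR)-7-methoxy-1,4,4,6-tetramethyl-1-(triethylsilyloxy)-2,3,3a,4,8,8a-hexahydroazulen-5(1H)-ylidene]ethyl}-2,2,5a-trimethyl-7-oxo-3-(triethylsilyloxy)decahydro-1-benzoxepine-6-carboxylate | CC1=C(OC)C[C@H]2[C@](C)(O[Si](CC)(CC)CC)CC[C@H]2C(C)(C)/C1=C/CC3(C(=O)OC(C)(C)C)[C@@]4(C)CC[C@H](O[Si](CC)(CC)CC)C(C)(C)O[C@@H]4CCC3=O
F2 | step 6 | 4-[(2R,3R)-3-{2-[(2S)-3,3-dimethyloxiran-2-yl]ethyl}-3-methyloxiran-2-yl]butan-2-one | CC(=O)CC[C@H]1O[C@]1(C)CC[C@@H]2OC2(C)C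
F3 | step 6 | triethyl({4-[(2R,3R)-3-{2-[(2S)-3,3-dimethyloxiran-2-yl]ethyl}-3-methyloxiran-2-yl]but-1-en-2-yl}oxy)silane | C=C(O[Si](CC)(CC)CC)CC[C@H]1O[C@]1(C)CC[C@@H]2OC2(C)C
F4 | step 6 | (3S,5aR,9aR)-2,2,5a-trimethyl-3-(triethylsilyloxy)octahydro-1-benzoxepin-7(2H)-one | C1[C@@]2(C)CC[C@H](O[Si](CC)(CC)CC)C(C)(C)O[C@@H]2CCC1=O
F5 | step 6 | (3S,5aR,9aR)-2,2,5a-trimethyl-3-(triethylsilyloxy)-3,4,5,5a,6,9a-hexahydro-1-benzoxepin-7(2H)-one | C1[C@@]2(C)CC[C@H](O[Si](CC)(CC)CC)C(C)(C)O[C@@H]2C=CC1=O
F6 | step 6 | tert-butyl (3S,5aR,9aR)-2,2,5a-trimethyl-7-oxo-3-(triethylsilyloxy)-2,3,4,5,5a,6,7,9a-octahydro-1-benzoxepine-6-carboxylate | CC(C)(C)OC(=O)C1[C@@]2(C)CC[C@H](O[Si](CC)(CC)CC)C(C)(C)O[C@@H]2C=CC1=O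
F7 | step 18 | (1R,3aR,8aR)-5-ethynyl-7-methoxy-1,4,4,6-tetramethyl-1-(triethylsilyloxy)-1,2,3,3a,4,5,8,8a-octahydroazulen-5-ol | COC1=C(C)C(O)(C#C)C(C)(C)[C@@H]2CC[C@@](C)(O[Si](CC)(CC)CC)[C@@H]2C1
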